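**Assumption:** the β‑diketone is drawn as its keto–enol tautomer, which forms spontaneously. (R)‑Methyl hydrogen 3‑methylglutarate, (R)‑diphenylprolinol TMS ether and 2‑methyl‑1‑propenylmagnesium bromide are taken as catalogue items.

## Retrosynthetic overview

1. The curcuminoid is made last by a Pabon aldol condensation of aryl‑ether aldehyde 14 with feruloylacetone 16; no protecting groups are used anywhere.
2. Key step: the aryl ether and both allylic C–O stereocentres come from one Pd(0)‑catalysed cis‑1,4‑aryloxy‑hydroxylation of (+)‑α‑turmerone monoepoxide 12 with vanillin. This replaces the obvious Mitsunobu/SNAr etherification of a pre‑oxygenated bisabolane.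
3. α‑Turmerone 11 comes from a Weinreb amide plus isobutenyl Grignard; its 1,3‑diene comes from the kinetic dienyl triflate of enone 7 by Negishi methylation.
4. The only ring formed is the cyclohexene, by an organocatalytic Michael/aldol annulation of aldehyde 4 with methyl vinyl ketone. The side‑chain methyl stereocentre comes from the chiral pool (hemiester 1) and the ring stereocentre from the catalyst. Both arenes come from vanillin.

## Route

**Step 1**
Reactants: 1, (R)‑methyl hydrogen 3‑methylglutarate
Product: 2, methyl (R)‑5‑hydroxy‑3‑methylpentanoate (used crude; partial lactonisation is harmless)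
Conditions: BH3·SMe2 (1.1 equiv), THF, −10 °C → rt; MeOH quench
Reagents that add atoms: none
Why: Chemoselective borane reduction of a carboxylic acid in the presence of a methyl ester; the stereocentre is not touched.

**Step 2**
Reactants: 2
Product: 3, (R)‑5‑hydroxy‑N‑methoxy‑N,3‑dimethylpentanamide
Conditions: MeNH(OMe)·HCl (1.5 equiv), i‑PrMgCl (4.5 equiv), THF, −20 → 0 °C
Reagents that add atoms: N,O‑dimethylhydroxylamine hydrochloride, CNOC.Cl
Why: Magnesium‑amide aminolysis of the ester (or its lactone) gives the Weinreb amide, a base‑stable acyl equivalent that survives the annulation, enolisation and Negishi steps.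

**Step 3**
Reactants: 3
Product: 4, (R)‑N‑methoxy‑N,3‑dimethyl‑5‑oxopentanamide
Conditions: TEMPO (10 mol %), PhI(OAc)2 (1.1 equiv), CH2Cl2, rt
Reagents that add atoms: none
Why: Oxoammonium (TEMPO/BAIB) oxidation of a primary alcohol stops at the aldehyde, and the β‑stereocentre cannot epimerise.

**Step 4**
Reactants: 4; 5, methyl vinyl ketone
Product: 6, (3S,4R)‑4‑formyl‑N‑methoxy‑N,3‑dimethyl‑7‑oxooctanamide
Conditions: (R)‑α,α‑diphenylprolinol TMS ether (10 mol %), ethyl 3,4‑dihydroxybenzoate (20 mol %), 5 (1.5 equiv), neat, 4 °C, 36–48 h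
Reagents that add atoms: methyl vinyl ketone (5), C=CC(C)=O
Why: Enamine‑catalysed asymmetric Michael addition in which the (E)‑enamine attacks the H‑bond‑activated enone on the face away from the CPh2OTMS group, so the (R)‑catalyst sets the new (4R) centre under catalyst control.

**Step 5**
Reactants: 6
Product: 7, (3S)‑N‑methoxy‑N‑methyl‑3‑[(1R)‑4‑oxocyclohex‑2‑en‑1‑yl]butanamide
Conditions: 0.1 M aq. KOH, n‑Bu4NOH (cat.), THF/Et2O, 40 °C; stop at full conversion
Reagents that add atoms: none
Why: Intramolecular aldol condensation (second half of a Robinson annulation) closes the six‑membered ring faster than the branched aldehyde α‑centre epimerises, and the Weinreb amide is inert to dilute hydroxide.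

**Step 6**
Reactants: 7
Product: 8, (4R)‑4‑[(2S)‑4‑[methoxy(methyl)amino]‑4‑oxobutan‑2‑yl]cyclohexa‑1,5‑dien‑1‑yl trifluoromethanesulfonate
Conditions: LDA (1.1 equiv), THF, −78 °C; then PhNTf2 (1.15 equiv), −78 → 0 °C
Reagents that add atoms: N‑phenyl‑bis(trifluoromethanesulfonimide), O=S(=O)(N(c1ccccc1)S(=O)(=O)C(F)(F)F)C(F)(F)F
Why: Kinetic α′‑deprotonation of the enone (several pKa units more acidic than the amide α‑CH2) gives the cross‑conjugated dienolate, and O‑triflation fixes the 2,4‑diene regiochemistry without touching either stereocentre.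

**Step 7**
Reactants: 8
Product: 9, (3S)‑N‑methoxy‑N‑methyl‑3‑[(1R)‑4‑methylcyclohexa‑2,4‑dien‑1‑yl]butanamide
Conditions: Me2Zn (1.5 equiv), Pd(PPh3)4 (5 mol %), THF, 0 °C → rt
Reagents that add atoms: dimethylzinc, C[Zn]C
Why: Negishi coupling of the dienyl triflate installs the ring methyl; the organozinc does not add to the Weinreb amide, and staying at or below rt avoids [1,5]‑H shifts that would scramble C1.

**Step 8**
Reactants: 9; 10, 2‑methyl‑1‑propenylmagnesium bromide
Product: 11, (+)‑α‑turmerone, (6S)‑2‑methyl‑6‑[(1R)‑4‑methylcyclohexa‑2,4‑dien‑1‑yl]hept‑2‑en‑4‑one (handle under argon)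
Conditions: 10 (0.5 M in THF, 1.5 equiv), THF, 0 °C; cold aq. NH4Cl
Reagents that add atoms: 2‑methyl‑1‑propenylmagnesium bromide (10), CC(C)=C[Mg]Br
Why: Weinreb ketone synthesis, where the chelated tetrahedral intermediate prevents over‑addition and collapses on work‑up to the conjugated enone.

**Step 9**
Reactants: 11
Product: 12, (6S)‑2‑methyl‑6‑[(1R,4R,6S)‑1‑methyl‑7‑oxabicyclo[4.1.0]hept‑2‑en‑4‑yl]hept‑2‑en‑4‑one (used crude, cold)
Conditions: DMDO (1.0 equiv, acetone), CH2Cl2, −40 → −20 °C; evaporate cold
Reagents that add atoms: dimethyldioxirane, CC1(C)OO1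
Why: Neutral electrophilic epoxidation picks the most electron‑rich, trisubstituted diene terminus (the enone alkene is deactivated) and should add anti to the pseudo‑axial side chain as in α‑phellandrene‑type dienes, setting the epoxide CH carbon (the future carbinol centre); the ratio is expected to be moderate and the minor syn‑epoxide is removed after step 10.

**Step 10**
Reactants: 12; 13, vanillin
Product: 14, 4‑{[(1R,4S,6R)‑4‑hydroxy‑3‑methyl‑6‑[(2S)‑6‑methyl‑4‑oxohept‑5‑en‑2‑yl]cyclohex‑2‑en‑1‑yl]oxy}‑3‑methoxybenzaldehyde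
Conditions: Pd(PPh3)4 (5 mol %), 13 (1.3 equiv), THF, 0 °C → rt; 12 added slowly
Reagents that add atoms: vanillin (13), COc1cc(C=O)ccc1O
Why: Tsuji–Trost opening of a diene monoepoxide, in which Pd(0) ionises the tertiary allylic C–O bond anti to the epoxide and the phenoxide (formed by the liberated alkoxide) attacks the distal secondary allyl terminus anti to Pd, so double inversion gives the cis‑1,4 aryloxy alcohol with both oxygens trans to the side chain.

**Step 11**
Reactants: 13, vanillin; 15, acetylacetone
Product: 16, feruloylacetone, (E)‑6‑(4‑hydroxy‑3‑methoxyphenyl)hex‑5‑ene‑2,4‑dione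
Conditions: 15 (3 equiv), B2O3, EtOAc, 70 °C; then 13 (1 equiv), B(On‑Bu)3, n‑BuNH2 (0.2 equiv, slow addition), 70 °C; 0.4 M HCl, 60 °C
Reagents that add atoms: acetylacetone (15), CC(=O)CC(C)=O
Why: Pabon condensation, where boron chelation of the diketone blocks Knoevenagel reaction at the central carbon and directs aldol condensation to a terminal methyl, with excess acetylacetone suppressing bis‑condensation.

**Step 12**
Reactants: 14; 16
Product: 17, bisabolocurcumin ether (target)
Conditions: 16 (1.5 equiv), B2O3 (1 equiv), EtOAc, 60 °C, 30 min; add 14, B(On‑Bu)3 (2 equiv); n‑BuNH2 (0.3 equiv, slow addition), 60 °C, 4 h; then 5 % aq. AcOH, 40 °C, 1 h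
Reagents that add atoms: feruloylacetone (16), COc1cc(/C=C/C(=O)CC(C)=O)ccc1O
Why: Second Pabon condensation at the remaining terminal methyl of the boron‑chelated diketone gives the (E)‑styryl unit, while the unactivated side‑chain ketone does not compete and mild acid decomplexation spares the allylic aryl ether and all four stereocentres.

## Compound list

1 | (R)‑methyl hydrogen 3‑methylglutarate | COC(=O)C[C@H](C)CC(=O)O | starting material
2 | methyl (R)‑5‑hydroxy‑3‑methylpentanoate | COC(=O)C[C@H](C)CCO | intermediate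
3 | (R)‑5‑hydroxy‑N‑methoxy‑N,3‑dimethylpentanamide | CON(C)C(=O)C[C@H](C)CCO | intermediate
4 | (R)‑N‑methoxy‑N,3‑dimethyl‑5‑oxopentanamide | CON(C)C(=O)C[C@H](C)CC=O | intermediate
5 | methyl vinyl ketone | C=CC(C)=O | starting material
6 | (3S,4R)‑4‑formyl‑N‑methoxy‑N,3‑dimethyl‑7‑oxooctanamide | CON(C)C(=O)C[C@H](C)[C@H](C=O)CCC(C)=O | intermediate
7 | (3S)‑N‑methoxy‑N‑methyl‑3‑[(1R)‑4‑oxocyclohex‑2‑en‑1‑yl]butanamide | CON(C)C(=O)C[C@H](C)[C@@H]1C=CC(=O)CC1 | intermediate
8 | (4R)‑4‑[(2S)‑4‑[methoxy(methyl)amino]‑4‑oxobutan‑2‑yl]cyclohexa‑1,5‑dien‑1‑yl triflate | CON(C)C(=O)C[C@H](C)[C@@H]1C=CC(OS(=O)(=O)C(F)(F)F)=CC1 | intermediate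
9 | (3S)‑N‑methoxy‑N‑methyl‑3‑[(1R)‑4‑methylcyclohexa‑2,4‑dien‑1‑yl]butanamide | CON(C)C(=O)C[C@H](C)[C@@H]1C=CC(C)=CC1 | intermediate
10 | 2‑methyl‑1‑propenylmagnesium bromide | CC(C)=C[Mg]Br | starting material
11 | (+)‑α‑turmerone, (6S)‑2‑methyl‑6‑[(1R)‑4‑methylcyclohexa‑2,4‑dien‑1‑yl]hept‑2‑en‑4‑one | CC(C)=CC(=O)C[C@H](C)[C@@H]1C=CC(C)=CC1 | intermediate
12 | (6S)‑2‑methyl‑6‑[(1R,4R,6S)‑1‑methyl‑7‑oxabicyclo[4.1.0]hept‑2‑en‑4‑yl]hept‑2‑en‑4‑one | CC(C)=CC(=O)C[C@H](C)[C@@H]1C=C[C@@]2(C)O[C@H]2C1 | intermediate
13 | vanillin | COc1cc(C=O)ccc1O | starting material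
14 | 4‑{[(1R,4S,6R)‑4‑hydroxy‑3‑methyl‑6‑[(2S)‑6‑methyl‑4‑oxohept‑5‑en‑2‑yl]cyclohex‑2‑en‑1‑yl]oxy}‑3‑methoxybenzaldehyde | O=Cc1ccc(O[C@H]2C=C(C)[C@@H](O)C[C@@H]2[C@@H](C)CC(=O)C=C(C)C)c(OC)c1 | intermediate
15 | acetylacetone | CC(=O)CC(C)=O | starting material
16 | feruloylacetone, (E)‑6‑(4‑hydroxy‑3‑methoxyphenyl)hex‑5‑ene‑2,4‑dione | COc1cc(/C=C/C(=O)CC(C)=O)ccc1O | intermediate
17 | bisabolocurcumin ether | COc1cc(/C=C/C(=O)/C=C(O)/C=C/c2ccc(O[C@H]3C=C(C)[C@@H](O)C[C@@H]3[C@@H](C)CC(=O)C=C(C)C)c(OC)c2)ccc1O | target

## Summary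

Total steps: 12. Longest linear sequence: 11 (steps 1–10, then 12); step 11 is a one‑step side branch.

**Three steps most likely to fail, with fallbacks**

1. **Step 9 (epoxidation).** The risks are modest facial selectivity from a remote stereocentre, over‑oxidation, and the lability of a tertiary allylic epoxide. Fallback: avoid the diene oxide altogether.
   - Rubottom α′‑hydroxylation of enone 7 installs the secondary oxygen.
   - MeMgBr/CeCl3 adds anti to that oxygen to give the cis‑diol.
   - Isobutenyl Grignard on the Weinreb amide, then cyclic carbonate formation.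
   - Pd(0) ionises the carbonate with loss of CO2 to the same alkoxy‑π‑allyl used in step 10.

2. **Step 10 (Pd cis‑1,4‑aryloxylation).** The risks are Pd‑induced isomerisation of the epoxide, attack at the tertiary terminus, and slow ionisation on the face syn to the side chain. Fallback: make both C–O bonds by cycloaddition and form the ether at the arene instead.
   - Singlet‑oxygen [4+2] on 11 (anti to the side chain), then thiourea reduction, gives the cis‑diol.
   - Mono‑silylate the less hindered hydroxyl.
   - SNAr of the remaining alkoxide on 4‑fluoro‑3‑methoxybenzaldehyde (retention at carbon), then desilylate.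
   - This fallback is weaker than the others: the side‑chain ketone may enolise and condense with the aryl aldehyde under the SNAr base, and the mono‑silylation selectivity is uncertain.

3. **Step 12 (final Pabon condensation).** The risks are competing condensation at the side‑chain ketone and loss of the allylic aryl ether during decomplexation. Fallback: reverse the order of events. Use the BF2 chelate of curcumin (one step from curcumin and BF3·OEt2, with the C‑nucleophilic diketone masked) in excess as the phenol nucleophile in step 10, then remove BF2 with sodium oxalate in aqueous MeOH.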